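(The runs are calculated for substances that don't exist; the scatter is artificial.)

A ratio was what I reckoned with: of the J charged, the part lost divided by the part kept as L.

| flask | J | G | remark | time |
|---|---|---|---|---|
| south-west | 0.20 M (in portions, 2) | 1 mM | the very flask that is asked about, followed so far; portions every 6.0 s |  |
| south-east | 0.30 M (in portions, 2) | 1 mM | run made earlier; portions every 6.0 s |  |
| flask | 0.20 M (in portions, 2) | 1.0 mM | the portions of J follow each other after 6.0 s, the first at the start | 2.0 h |

| run | time / min | L / % | J / % |
|---|---|---|---|
| south-west | 6.00 | 86.4 | 0 |
| south-west | 12.0 | 85.6 | 0.2 |
| south-west | 20.0 | 86.8 | 0 |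
| south-west | 25.0 | 86.0 | 0.2 |
| south-east | 4.00 | 76.8 | 0.4 |
| south-east | 8.00 | 76.3 | 0.3 |
| south-east | 20.0 | 75.8 | 0 |
| south-east | 50.0 | 75.9 | 0 |

(each reading ± 0.5 percentage points)

- why nothing more happens at 2.0 h, or that something still does (no working catalyst is left / forward and back rates have come level / it is still moving / all of J has reacted)
- how much L there is at 2.0 h, in percent of the J charged

- the reaction counts as stopped when no species that holds the J changes by six tenths of a point or more over the second half of the time

Both parts of that ratio are sums over the same minutes, so time dropped out of it once a run had gone flat. Both runs were flat within the scatter of 0.5 percentage points, with J at 0.2% or less at their latest readings.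

I built the flask up in steps. The main step alone, J to L over G, put L at 100%. The south-west run instead averaged 86.2%, so its loss ratio, lost part over kept part, the inverse of a selectivity, read 0.160.

Next I added a side path. If it had the same order in J as the main step, the ratio stayed equal between charges at equal G. But the south-east run averaged 76.2%, a ratio of 0.312, about twice the other. So I took the side path as higher in J, and the two runs read the ratio as rising with the charge to the power 1.65.

Then came the rest. G at 1 mM and the 6.0 s between portions were equal in both runs, so they stayed out of this comparison. In the south-west run the second portion also came long before the first reading.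

The flask asked about is the south-west run carried on, so I committed to a ratio of 0.160 and L at 86.2%, with J, the limiting reagent, used up, as its reading of 0.2% at 25.0 min allowed within the scatter.

The forecast was 86.2%, with the end given as "all of J has reacted", on the ground that “With no J left, nothing can feed L”.

The flask gave 86.1% at 2.0 h, and its end was: all of J has reacted, with J at 0%.

    J + G → E (k = 66.0 L mol⁻¹ s⁻¹)
    E → G + L (k = 3.40 s⁻¹)
    2 J → Z (k = 0.0190 L mol⁻¹ s⁻¹)

In this flask the result put the loss ratio at 0.162, beside the 0.160 read from the south-west run. The lost part stood as Z, counted by the J it holds, at 13.9%. The neighbouring flask differed in one setting, 0.12 M of J. Scaling 0.160 by the charge to the power 1.65 gave it a ratio of 0.0690, and so L at 93.5%. That flask gave L at 93.3%, with Z at 6.65%.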